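**Assumptions.** (−)-Dehydrocostus lactone (CAS 477-43-0, a catalogue natural product) is taken as the commercial starting material; it already carries the 5-7-5 guaianolide core and the four native stereocentres of each half. Guaianolide numbering is used: unprimed = the diol half, primed = the spiro-ketone half. "α" is the face bearing H-1 and H-5. Reagents and catalysts are named in the conditions and are not numbered.

## Retrosynthetic overview

1. Ainsliadimer A (6) ⇐ intramolecular aldol (C3–C4′ bond) of hydroxy-diketone 5; this closes the linking cyclopentane.
2. 5 ⇐ acid hydrolysis of the spiro-dihydropyran enol ether 4, which unmasks the C3′ ketone and the C4 tertiary alcohol.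
3. 4 ⇐ hetero-Diels–Alder homodimerisation of dehydrozaluzanin C (3), forming O–C4 and C15–C15′.
4. 3 ⇐ allylic C3 oxidation (SeO2, then alcohol oxidation) of commercial (−)-dehydrocostus lactone (1).
5. Ring order: 5-7-5 lactone cores purchased → dihydropyran (HDA) → opened → central cyclopentane (aldol).

## Route

**Step 1**
Reactants: 1, (−)-dehydrocostus lactone (guaia-4(15),10(14),11(13)-trien-12,6α-olide; H-1α, H-5α, H-6β, H-7α; 1R,5R,6S,7S)
Product: 2, 3-epizaluzanin C (isozaluzanin C; the 3α-hydroxy derivative of 1, 3R)
Conditions: SeO2 (0.5 equiv), t-BuOOH (2 equiv, 5.5 M in decane), CH2Cl2, 0 °C → rt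
Reagents that add atoms: selenium dioxide, O=[Se]=O (delivers the C3 oxygen); tert-butyl hydroperoxide, CC(C)(C)OO (terminal oxidant that regenerates Se(IV))
Why: Catalytic SeO2 allylic oxidation (ene reaction at the electron-rich C4=C15 olefin, then [2,3]-sigmatropic shift) hydroxylates the allylic CH2 at C3 in preference to the methines and the electron-poor lactone methylene, with oxygen delivered to the convex α-face; this centre is removed in step 2, so its configuration does not matter.

**Step 2**
Reactants: 2, 3-epizaluzanin C
Product: 3, dehydrozaluzanin C (3-oxoguaia-4(15),10(14),11(13)-trien-12,6α-olide)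
Conditions: Dess–Martin periodinane (1.3 equiv), NaHCO3, CH2Cl2, 0 °C → rt; keep 3 cold and dilute until step 3
Reagents that add atoms: none
Why: Dess–Martin oxidation of the secondary allylic alcohol gives the s-cis-locked α-methylene cyclopentanone without touching the olefins or lactone; no stereocentre is formed and C1/C5 are not epimerised under buffered conditions.

**Step 3**
Reactants: 3, dehydrozaluzanin C (2 molecules: one as 1-oxadiene O=C3′–C4′=C15′, one as dienophile C4=C15)
Product: 4, spiro-dihydropyran HDA dimer (ring O–C3′=C4′–C15′H2–C15H2–C4; C4 is spiro with the pyran O on the α-face and C15 on the β-face; the unprimed half keeps its C3 ketone)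
Conditions: BINOL (0.5–1 equiv, H-bond donor), neat film, 50 °C, 60 h, dark; recycle recovered 3
Reagents that add atoms: none
Why: Hydrogen-bond-activated inverse-demand hetero-Diels–Alder dimerisation with acrolein-dimer regiochemistry (O to the α-carbon C4, β-carbon C15′ to C15); the oxadiene adds to the convex α-face of the dienophile, anti to C6 on C5, which sets the only new stereocentre (C4, O α).

**Step 4**
Reactants: 4, spiro-dihydropyran HDA dimer
Product: 5, hydroxy-diketone (4α-hydroxy-3-oxo half joined through C15H2–C15′H2 to C4′ of a 3′-oxo half; C4′–H is an inconsequential epimer mixture)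
Conditions: 1 N aq. HCl, THF, rt
Reagents that add atoms: water, O
Why: Acid-catalysed enol-ether hydrolysis (C4′ protonation, water addition to the C3′ oxocarbenium, hemiketal collapse) releases the C3′ ketone and the C4 tertiary alcohol; the C4–O bond is never broken, so C4 keeps its configuration, and the exocyclic olefins and lactones tolerate dilute acid at rt.

**Step 5**
Reactants: 5, hydroxy-diketone
Product: 6, (+)-ainsliadimer A (target)
Conditions: DBU (0.5–1 equiv), CH2Cl2, 20 °C
Reagents that add atoms: none
Why: Reversible intramolecular aldol (5-membered ring closure) of the C4′ enolate onto the C3 ketone; the β-disposed C15 tether forces a cis-fused bicyclo[3.3.0] junction (C3–OH α, cis to C4–OH), and the quaternary C4′ forms by attack through the convex α-face of the primed half (anti to C6′) under thermodynamic control, with dehydration impossible because C4′ is quaternary.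

## Compound list

1 | (−)-dehydrocostus lactone | C=C1C(=O)O[C@@H]2[C@@H]3[C@@H](CCC3=C)C(=C)CC[C@@H]12 | starting material
2 | 3-epizaluzanin C (3α-OH) | C=C1C(=O)O[C@@H]2[C@@H]3[C@@H](C[C@@H](O)C3=C)C(=C)CC[C@@H]12 | intermediate
3 | dehydrozaluzanin C | C=C1C(=O)O[C@@H]2[C@@H]3[C@@H](CC(=O)C3=C)C(=C)CC[C@@H]12 | intermediate
4 | spiro-dihydropyran HDA dimer | C=C1C(=O)O[C@@H]2[C@@H]3[C@@H](CC(=O)[C@]34CCC5=C(O4)C[C@H]6C(=C)CC[C@H]7C(=C)C(=O)O[C@@H]7[C@@H]56)C(=C)CC[C@@H]12 | intermediate
5 | hydroxy-diketone (C4′ unassigned, epimer mixture) | C=C1C(=O)O[C@@H]2[C@@H]3[C@@H](CC(=O)[C@]3(O)CCC4C(=O)C[C@H]5C(=C)CC[C@H]6C(=C)C(=O)O[C@@H]6[C@@H]45)C(=C)CC[C@@H]12 | intermediate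
6 | (+)-ainsliadimer A | C=C1C(=O)O[C@@H]2[C@@H]3[C@@H](C[C@@]4(O)[C@]3(O)CC[C@]43C(=O)C[C@H]4C(=C)CC[C@H]5C(=C)C(=O)O[C@@H]5[C@H]43)C(=C)CC[C@@H]12 | target

## Summary

**Total step count:** 5
**Longest linear sequence:** 5 (step 3 combines two molecules of the same intermediate)

**Steps most likely to fail, with fallbacks**

1. **Step 3 (HDA dimerisation).** Risks are polymerisation, low conversion, or reaction at the lactone methylenes. Fallback: join the halves stepwise by radical chemistry instead of cycloaddition. Mask the lactone methylenes as Me2NH Michael adducts, convert one monomer to the 4α-hydroxy-15-iodo ketone (α-face epoxidation of the enone, then iodide opening), and add its C15 radical (Giese) to the enone of a second masked monomer. Unmasking (MeI, then base) gives 5 directly.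
2. **Step 1 (SeO2 allylic oxidation).** Risks are competing C9 oxidation, over-oxidation and a moderate yield. Fallback: build 3 from (−)-α-santonin, whose C3 carbonyl is present from the start. Photochemical santonin-to-guaianolide rearrangement (hν, AcOH) gives the 5-7-5 core; elimination of the C10 acetate and selenoxide eliminations then install the C10=C14, C4=C15 and C11=C13 methylenes. No allylic C–H oxidation is needed.
3. **Step 5 (aldol).** Risks are the wrong C4′ epimer, retro-aldol, or base-induced Michael side reactions. Fallback: skip 5 and close the ring from enol ether 4 by a Lewis-acid Mukaiyama-type aldol (TiCl4 or BF3·OEt2, −78 °C). The enol-ether carbon C4′ attacks the activated C3 ketone while still tethered through oxygen, and aqueous work-up of the bridged oxocarbenium releases the C3′ ketone and C4–OH.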